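A direct plan would keep ring A as a benzyl-protected phloroglucinol and close ring C last, in one flask, from an aryne.
It would make the o-silylaryl triflate A1 in five linear steps from 3,5-bis(benzyloxy)phenol, and the potassium trans-glycidate A2 from 4-(benzyloxy)benzaldehyde by Wittig reaction, dioxirane epoxidation and ester cleavage.
Fluoride would then join A1 and A2 (aryne formation, carboxylate addition, 1,3-acyl shift, phenoxide opening of the epoxide) to the tetrabenzyl dihydroflavonol A3, and hydrogenolysis would give the target.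
Weak point 1, the aryne/acyl-shift/epoxide-opening cascade: it would stake ring C and both stereocentres on an untested combination at the end of the longest sequence. The aryl anion can be protonated before the acyl shift, the carboxylate must attack the aryne carbon next to the benzyl group, and a 6′-alkoxy phenoxide is known to favour 5-exo opening of such epoxides to benzofuranones.
Weak point 2, the five-step run-up to A1: it would form a single C–C bond of the target, and its ortho-bromination has to beat the equally activated carbon para to the hydroxyl.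
Weak point 3, the epoxidation that sets C2 and C3: its facial sense would be a forecast, its optical purity would have to be raised by recrystallisation, and the labile glycidate would then have to survive fluoride at 40 °C.

**Retrosynthetic overview**
The target is cut at C2–C1′: ring B would be added to the C2=C3 bond of a flat 8-benzyl-5,7-dioxygenated chromone by an enantioselective rhodium-catalysed conjugate arylation, which dearomatises the γ-pyranone into ring C and sets C2.
Ring C is therefore closed first (O1–C2 bond, from the enaminone of a 2-hydroxyacetophenone), before ring B exists; C3–O follows last, by oxidation of the enol silane anti to the new aryl group, so that C2 controls C3.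
The C8–CH2 bond comes from a Negishi coupling at an iodide placed ortho to the chelated hydroxyl of the acetophenone.
No aryne, epoxide or 6-endo/5-exo choice occurs, the chromone is three steps from a catalogue ketone, and the absolute sense rests on one catalyst-controlled step whose ligand is available in both forms.

Key step: step 4

Remark: 1-[2,4-bis(benzyloxy)-6-hydroxyphenyl]ethan-1-one, 4-(benzyloxy)benzyl chloride and 4-(benzyloxy)phenylboronic acid are taken as catalogue compounds. The 3-O-silyl group formed in the oxidation is kept until the last step, so that the air- and base-sensitive free α-ketol is released only at the end.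

Step 1
Reactants: 1 1-[2,4-bis(benzyloxy)-6-hydroxyphenyl]ethan-1-one
Product: 2 1-[4,6-bis(benzyloxy)-2-hydroxy-3-iodophenyl]ethan-1-one
Conditions: BnMe3N+ ICl2− (1.05 equiv), CaCO3 (1.5 equiv), CH2Cl2–MeOH (5:2), rt, dark
Reagents that add atoms: benzyltrimethylammonium dichloroiodate, C[N+](C)(C)Cc1ccccc1.Cl[I-]Cl
Why: Electrophilic iodination of a chelated phenol with a dichloroiodate salt, which should go to the only carbon ortho to the free hydroxyl (C3), as it does in 5-hydroxyflavones, and not to C5, which is screened by two benzyloxy groups; this carbon becomes C8 of the target.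

Step 2
Reactants: 2 1-[4,6-bis(benzyloxy)-2-hydroxy-3-iodophenyl]ethan-1-one
Product: 4 5,7-bis(benzyloxy)-8-iodo-4H-chromen-4-one, via enaminone 3 (not isolated)
Conditions: Me2NCH(OMe)2 (2.5 equiv), toluene, 100 °C; evaporation; then conc. HCl, CH2Cl2, rt
Reagents that add atoms: N,N-dimethylformamide dimethyl acetal, COC(OC)N(C)C
Why: Enaminone formation at the acetyl methyl group followed by acid-induced addition of the phenol to the β-carbon and loss of dimethylamine, the standard synthesis of 2,3-unsubstituted chromones from 2-hydroxyacetophenones, which closes ring C as a flat pyranone before ring B is present.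

Step 3
Reactants: 4 5,7-bis(benzyloxy)-8-iodo-4H-chromen-4-one; 5 1-(benzyloxy)-4-(chloromethyl)benzene
Product: 7 5,7-bis(benzyloxy)-8-[4-(benzyloxy)benzyl]-4H-chromen-4-one, via benzylzinc chloride 6 (not isolated)
Conditions: 5 (1.5 equiv), Zn dust, LiCl, THF, 25 °C; then 4, Pd(OAc)2 (2 mol %), 2-dicyclohexylphosphino-2′,6′-dimethoxybiphenyl (SPhos, 4 mol %), THF, 25 → 50 °C
Reagents that add atoms: zinc dust, [Zn] (zinc of 6 only)
Why: Negishi cross-coupling of a benzylic zinc chloride, formed by LiCl-assisted zinc insertion, with the aryl iodide at zerovalent palladium carrying a bulky biaryl dialkylphosphine, which tolerates the two ortho substituents and leaves the enone and the benzyl ethers untouched.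

Step 4
Reactants: 7 5,7-bis(benzyloxy)-8-[4-(benzyloxy)benzyl]-4H-chromen-4-one; 8 [4-(benzyloxy)phenyl]boronic acid
Product: 9 (2S)-5,7-bis(benzyloxy)-8-[4-(benzyloxy)benzyl]-2-[4-(benzyloxy)phenyl]-2,3-dihydro-4H-chromen-4-one
Conditions: [Rh(OH)(cod)]2 (1.5 mol %), (S)-2,2′-bis[bis(3,4,5-trifluorophenyl)phosphino]-6,6′-dimethoxy-1,1′-biphenyl (3.3 mol %), 8 (3 equiv), toluene–H2O (10:1), 30 °C
Reagents that add atoms: none
Why: Hayashi–Miyaura reaction: the aryl group passes from boron to a hydroxo complex of monovalent rhodium, the C2=C3 bond of the benzopyranone inserts into the Rh–aryl bond with the aryl group going to C2, and water protonates the resulting oxa-π-allyl rhodium enolate and regenerates Rh–OH. The closest known reaction is the rhodium-catalysed asymmetric 1,4-addition of arylboronic acids to chromones with electron-poor atropisomeric bisphosphines, which gives 2-arylchroman-4-ones (flavanones) of the 5,7-dioxygenated type. No ring is closed: ring C already exists as the flat γ-pyranone of 7 and is dearomatised as C2 becomes sp3. The C2 stereocentre is set by the ligand alone (7 is achiral): by the model for cyclic enones the (S)-bisphosphine, which gives (S)-3-arylcyclohexanones, should deliver the aryl group to the corresponding face of C2 and give (2S), the arrangement that becomes (2R) once C3 carries oxygen; the (R)-ligand is equally available should the sense prove opposite. The step needs 1,4- over 1,2-addition and protonation of the rhodium enolate faster than β-aryloxide elimination (opening of ring C, which would erode the optical purity through the chalcone); the base-free aqueous medium, the π-acidic ligand and the low temperature should secure both, and the C5 and C8 substituents lie far from C2.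

Step 5
Reactants: 9 (2S)-5,7-bis(benzyloxy)-8-[4-(benzyloxy)benzyl]-2-[4-(benzyloxy)phenyl]-2,3-dihydro-4H-chromen-4-one
Product: 12 (2R,3R)-5,7-bis(benzyloxy)-8-[4-(benzyloxy)benzyl]-2-[4-(benzyloxy)phenyl]-3-(triethylsilyloxy)-2,3-dihydro-4H-chromen-4-one, via enol silane 10 (not isolated), via silyloxy epoxide 11 (not isolated)
Conditions: Et3SiOTf (1.3 equiv), Et3N (2.5 equiv), CH2Cl2, 0 °C, aq. NaHCO3 wash, used crude; then DMDO (1.2 equiv, in acetone), CH2Cl2, −40 → 0 °C; then PPTS (5 mol %), 0 °C → rt
Reagents that add atoms: triethylsilyl trifluoromethanesulfonate, CC[Si](CC)(CC)OS(=O)(=O)C(F)(F)F; dimethyldioxirane, CC1(C)OO1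
Why: Rubottom oxidation after soft enolisation (no free enolate, hence no retro-oxa-Michael opening that would racemise C2), in which the dioxirane should epoxidise the C3=C4 enol ether on the face anti to the C2 aryl group and acid-catalysed opening with 1,4-silyl shift should give the 2,3-trans α-silyloxy ketone, so that C3 (R) is set by substrate control from C2.

Step 6
Reactants: 12 (2R,3R)-5,7-bis(benzyloxy)-8-[4-(benzyloxy)benzyl]-2-[4-(benzyloxy)phenyl]-3-(triethylsilyloxy)-2,3-dihydro-4H-chromen-4-one
Product: 14 (2R,3R)-3,5,7-trihydroxy-8-(4-hydroxybenzyl)-2-(4-hydroxyphenyl)-2,3-dihydro-4H-chromen-4-one, via triethylsilyl ether 13 (not isolated)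
Conditions: H2 (1 atm), Pd(OH)2/C, THF–EtOAc, rt; filtration; then 1 M aq. HCl–THF (1:4), rt
Reagents that add atoms: none
Why: Hydrogenolysis of the four aryl benzyl ethers at 1 atm and neutral pH, under which the hydrogen-bonded C4 ketone, the diarylmethane and the O1–C2 bond of dihydroflavonol benzyl ethers are normally retained, followed by mild acid hydrolysis of the secondary silyl ether; neither operation touches C2 or C3.

**Compound list**

1 | 1-[2,4-bis(benzyloxy)-6-hydroxyphenyl]ethan-1-one | CC(=O)c1c(O)cc(OCc2ccccc2)cc1OCc1ccccc1 | starting material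
2 | 1-[4,6-bis(benzyloxy)-2-hydroxy-3-iodophenyl]ethan-1-one | CC(=O)c1c(O)c(I)c(OCc2ccccc2)cc1OCc1ccccc1 | intermediate
3 | (E)-1-[4,6-bis(benzyloxy)-2-hydroxy-3-iodophenyl]-3-(dimethylamino)prop-2-en-1-one | CN(C)/C=C/C(=O)c1c(O)c(I)c(OCc2ccccc2)cc1OCc1ccccc1 | intermediate (not isolated)
4 | 5,7-bis(benzyloxy)-8-iodo-4H-chromen-4-one | O=c1ccoc2c(I)c(OCc3ccccc3)cc(OCc3ccccc3)c12 | intermediate
5 | 1-(benzyloxy)-4-(chloromethyl)benzene (4-(benzyloxy)benzyl chloride) | ClCc1ccc(OCc2ccccc2)cc1 | starting material
6 | [4-(benzyloxy)benzyl]zinc chloride | Cl[Zn]Cc1ccc(OCc2ccccc2)cc1 | intermediate (not isolated)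
7 | 5,7-bis(benzyloxy)-8-[4-(benzyloxy)benzyl]-4H-chromen-4-one | O=c1ccoc2c(Cc3ccc(OCc4ccccc4)cc3)c(OCc3ccccc3)cc(OCc3ccccc3)c12 | intermediate
8 | [4-(benzyloxy)phenyl]boronic acid | OB(O)c1ccc(OCc2ccccc2)cc1 | starting material
9 | (2S)-5,7-bis(benzyloxy)-8-[4-(benzyloxy)benzyl]-2-[4-(benzyloxy)phenyl]-2,3-dihydro-4H-chromen-4-one | O=C1c2c(OCc3ccccc3)cc(OCc3ccccc3)c(Cc3ccc(OCc4ccccc4)cc3)c2O[C@H](c2ccc(OCc3ccccc3)cc2)C1 | intermediate
10 | (2S)-{5,7-bis(benzyloxy)-8-[4-(benzyloxy)benzyl]-2-[4-(benzyloxy)phenyl]-2H-chromen-4-yl}oxy(triethyl)silane | CC[Si](CC)(CC)OC1=C[C@@H](c2ccc(OCc3ccccc3)cc2)Oc2c(Cc3ccc(OCc4ccccc4)cc3)c(OCc3ccccc3)cc(OCc3ccccc3)c12 | intermediate (not isolated)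
11 | (2R,3R,4R)-5,7-bis(benzyloxy)-8-[4-(benzyloxy)benzyl]-2-[4-(benzyloxy)phenyl]-3,4-epoxy-4-(triethylsilyloxy)chromane (flavan numbering; oxirane oxygen anti to the C2 aryl group) | CC[Si](CC)(CC)O[C@]12c3c(OCc4ccccc4)cc(OCc4ccccc4)c(Cc4ccc(OCc5ccccc5)cc4)c3O[C@H](c3ccc(OCc4ccccc4)cc3)[C@H]1O2 | intermediate (not isolated)
12 | (2R,3R)-5,7-bis(benzyloxy)-8-[4-(benzyloxy)benzyl]-2-[4-(benzyloxy)phenyl]-3-(triethylsilyloxy)-2,3-dihydro-4H-chromen-4-one (2,3-trans) | O=C1c2c(OCc3ccccc3)cc(OCc3ccccc3)c(Cc3ccc(OCc4ccccc4)cc3)c2O[C@H](c2ccc(OCc3ccccc3)cc2)[C@H]1O[Si](CC)(CC)CC | intermediate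
13 | (2R,3R)-5,7-dihydroxy-8-(4-hydroxybenzyl)-2-(4-hydroxyphenyl)-3-(triethylsilyloxy)-2,3-dihydro-4H-chromen-4-one | O=C1c2c(O)cc(O)c(Cc3ccc(O)cc3)c2O[C@H](c2ccc(O)cc2)[C@H]1O[Si](CC)(CC)CC | intermediate (not isolated)
14 | (2R,3R)-3,5,7-trihydroxy-8-(4-hydroxybenzyl)-2-(4-hydroxyphenyl)-2,3-dihydro-4H-chromen-4-one | O=C1c2c(O)cc(O)c(Cc3ccc(O)cc3)c2O[C@H](c2ccc(O)cc2)[C@H]1O | target

**Summary**
Total steps: 6. Longest linear sequence: 6 (from 1).

**Steps most likely to fail, with fallbacks**

1. Step 4 (key step). Insertion into the electron-rich, vinylogous-ester enone may be slow, so that protodeboronation of 8 wins, or β-aryloxide elimination from the rhodium enolate may open ring C and lower the optical purity. Fallback: control by kinetic resolution instead of enantioselective C–C bond formation. Setting out from 7, conjugate addition of 8 under an achiral catalyst of divalent palladium (Pd(OCOCF3)2, 2,2′-bipyridine, AcOH–THF–H2O, 60 °C) would give the racemic 5,7-bis(benzyloxy)-8-[4-(benzyloxy)benzyl]-2-[4-(benzyloxy)phenyl]chroman-4-one F1. Asymmetric transfer hydrogenation (RuCl(p-cymene)(TsDPEN) of the antipode that reduces the (2R)-ketone faster, HCO2H–Et3N, EtOAc, rt, stopped near half conversion) would turn the (2R)-enantiomer into the cis-(2R,4R)-chroman-4-ol F2, which is separated, and would leave the (2S)-ketone, so that the route is rejoined at 9.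

2. Step 1. Iodination may occur at the carbon between the two benzyloxy groups, or twice. Fallback: let the phenol deliver the electrophile. Setting out from 1, boron-templated ortho-hydroxyalkylation (Nagata reaction) with 4-(benzyloxy)benzaldehyde and PhB(OH)2 (EtCO2H cat., toluene, Dean–Stark) can reach only the carbon ortho to the phenol oxygen and would give 1-{5,7-bis(benzyloxy)-4-[4-(benzyloxy)phenyl]-2-phenyl-4H-1,3,2-benzodioxaborinin-8-yl}ethan-1-one F3. Ionic hydrogenation of its doubly activated benzylic C–O bond (Et3SiH, TFA, CH2Cl2, −20 °C; aq. NaHCO3) would give 1-{4,6-bis(benzyloxy)-3-[4-(benzyloxy)benzyl]-2-hydroxyphenyl}ethan-1-one F4. Me2NCH(OMe)2 and then HCl would close the pyranone through (E)-1-{4,6-bis(benzyloxy)-3-[4-(benzyloxy)benzyl]-2-hydroxyphenyl}-3-(dimethylamino)prop-2-en-1-one F5, so that the route is rejoined at 7 (steps 1 to 3 are replaced).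

3. Step 3. Coupling at the doubly ortho-substituted iodide may be slow, so that homocoupling of the benzylzinc reagent and reduction of the iodide take over. Fallback: make the C8–C bond as an acyl bond and reduce afterwards. Setting out from 4, carbonylative Suzuki–Miyaura coupling with 8 (CO 1 atm, PdCl2(PPh3)2, K2CO3, anisole, 80 °C) would give 5,7-bis(benzyloxy)-8-[4-(benzyloxy)benzoyl]-4H-chromen-4-one F6. Ionic hydrogenation of this electron-rich diaryl ketone (Et3SiH, TFA, CH2Cl2, 0 °C → rt), which should leave the vinylogous-ester carbonyl of the chromone alone, would rejoin the route at 7.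

**Further compounds**
F1 | step 4 | racemic 5,7-bis(benzyloxy)-8-[4-(benzyloxy)benzyl]-2-[4-(benzyloxy)phenyl]chroman-4-one | O=C1CC(c2ccc(OCc3ccccc3)cc2)Oc2c(Cc3ccc(OCc4ccccc4)cc3)c(OCc3ccccc3)cc(OCc3ccccc3)c12
F2 | step 4 | (2R,4R)-5,7-bis(benzyloxy)-8-[4-(benzyloxy)benzyl]-2-[4-(benzyloxy)phenyl]chroman-4-ol (2,4-cis) | O[C@H]1c2c(OCc3ccccc3)cc(OCc3ccccc3)c(Cc3ccc(OCc4ccccc4)cc3)c2O[C@@H](c2ccc(OCc3ccccc3)cc2)C1
F3 | step 1 | 1-{5,7-bis(benzyloxy)-4-[4-(benzyloxy)phenyl]-2-phenyl-4H-1,3,2-benzodioxaborinin-8-yl}ethan-1-one (racemic at C4) | CC(=O)c1c(OCc2ccccc2)cc(OCc2ccccc2)c2C(c3ccc(OCc4ccccc4)cc3)OB(c3ccccc3)Oc12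
F4 | step 1 | 1-{4,6-bis(benzyloxy)-3-[4-(benzyloxy)benzyl]-2-hydroxyphenyl}ethan-1-one | CC(=O)c1c(O)c(Cc2ccc(OCc3ccccc3)cc2)c(OCc2ccccc2)cc1OCc1ccccc1
F5 | step 1 | (E)-1-{4,6-bis(benzyloxy)-3-[4-(benzyloxy)benzyl]-2-hydroxyphenyl}-3-(dimethylamino)prop-2-en-1-one | CN(C)/C=C/C(=O)c1c(O)c(Cc2ccc(OCc3ccccc3)cc2)c(OCc2ccccc2)cc1OCc1ccccc1
F6 | step 3 | 5,7-bis(benzyloxy)-8-[4-(benzyloxy)benzoyl]-4H-chromen-4-one | O=c1ccoc2c(C(=O)c3ccc(OCc4ccccc4)cc3)c(OCc3ccccc3)cc(OCc3ccccc3)c12
A1 | direct plan | 3,5-bis(benzyloxy)-2-[4-(benzyloxy)benzyl]-6-(trimethylsilyl)phenyl trifluoromethanesulfonate | C[Si](C)(C)c1c(OCc2ccccc2)cc(OCc2ccccc2)c(Cc2ccc(OCc3ccccc3)cc2)c1OS(=O)(=O)C(F)(F)F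
A2 | direct plan | potassium (2R,3S)-3-[4-(benzyloxy)phenyl]oxirane-2-carboxylate | O1[C@@H](c2ccc(OCc3ccccc3)cc2)[C@@H]1C(=O)[O-].[K+]
A3 | direct plan | (2R,3R)-5,7-bis(benzyloxy)-8-[4-(benzyloxy)benzyl]-2-[4-(benzyloxy)phenyl]-3-hydroxychroman-4-one | O=C1c2c(OCc3ccccc3)cc(OCc3ccccc3)c(Cc3ccc(OCc4ccccc4)cc3)c2O[C@H](c2ccc(OCc3ccccc3)cc2)[C@H]1O
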